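**Retrosynthetic overview**
1. Target ⇐ acetylation of C4–OH, hydride attack on a C4 ketone from the face syn to the C8 bridge, and O‑methylation of a C3 enol ⇐ a bicyclo[3.2.1]oct‑2‑ene‑4,8‑dione with a free C3 enol (diosphenol).
2. Key disconnection: C1–C8 and C2=C3 are cut together. Both carbocycles open to one monocyclic precursor, a 3‑methoxy‑3‑alkylfuran‑2,4‑dione (C8 = lactone carbonyl, C5 = its C3, C4 = ketone, C3 = OCH2) whose side chain ends in an α‑allyl aldehyde (C1–H, C2 = CHO).
3. Enabling feature: in the six‑membered ring C1–C2–C3–C4–C5–C8 the neighbours C8, C5, C4 and C3 all carry oxygen (a hidden 3‑methoxytetronic acid). C1 is α both to the C8 ketone and to C2, a hidden formyl carbon, so C1–C8 is a Claisen‑type retron and C2=C3 an aldol‑condensation retron.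
4. Ring order forward: temporary lactone ring (made first, opened in the key step) → five‑membered ring C1‑C8‑C5‑C6‑C7 → six‑membered ring, the last two in one flask.
5. C5/C6 come from an enantioselective Claisen rearrangement of a cinnamyl tetronate, C7 from a cuprate addition to the enal made by cross metathesis, and the allyl group from a palladium‑catalysed allylation.

Key step: step 9

In step 5, the enantiomer of the guanidinium catalyst that gives the (3S,1'R) series, made from the corresponding trans‑cyclohexane‑1,2‑diamine, is used.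

Step 1
Reactants: 1 methyl (E)-3-(3,4,5-trimethoxyphenyl)prop-2-enoate
Product: 2 (E)-3-(3,4,5-trimethoxyphenyl)prop-2-en-1-ol
Conditions: i-Bu2AlH (2.3 equiv), CH2Cl2, −78 °C → 0 °C; aq. potassium sodium tartrate
Reagents that add atoms: none
Why: 1,2-Reduction of a conjugated ester with i-Bu2AlH is the standard route to cinnamyl alcohols, leaves the E-alkene untouched and forms no stereocentre.

Step 2
Reactants: 3 methyl glycolate; 4 methoxyacetyl chloride
Product: 5 methyl 2-[(2-methoxyacetyl)oxy]acetate
Conditions: Et3N, DMAP (cat.), CH2Cl2, 0 °C → rt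
Reagents that add atoms: none
Why: This is a plain O-acylation of a primary alcohol by an acid chloride with amine base.

Step 3
Reactants: 5 methyl 2-[(2-methoxyacetyl)oxy]acetate
Product: 6 4-hydroxy-3-methoxyfuran-2(5H)-one (3-methoxytetronic acid)
Conditions: LiN(SiMe3)2 (2.2 equiv), THF, −78 °C → rt; 1 M HCl
Reagents that add atoms: none
Why: In this Lacey–Dieckmann cyclisation the α-alkoxy ester enolate attacks the glycolate ester 5-exo-trig, and formation of the very acidic tetronic acid as its lithium salt makes the closure irreversible and overrides the competing acyl shift of the glycolate enolate.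

Step 4
Reactants: 6 4-hydroxy-3-methoxyfuran-2(5H)-one; 2 (E)-3-(3,4,5-trimethoxyphenyl)prop-2-en-1-ol
Product: 7 3-methoxy-4-{[(E)-3-(3,4,5-trimethoxyphenyl)prop-2-en-1-yl]oxy}furan-2(5H)-one
Conditions: PPh3, DIAD, THF, 0 °C → rt
Reagents that add atoms: none
Why: Mitsunobu alkylation of a tetronic acid with a primary allylic alcohol takes place at the vinylogous acid oxygen O4 and should give the 4-alkoxybutenolide with the E-alkene intact.

Step 5
Reactants: 7 3-methoxy-4-{[(E)-3-(3,4,5-trimethoxyphenyl)prop-2-en-1-yl]oxy}furan-2(5H)-one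
Product: 8 (3S)-3-methoxy-3-[(1R)-1-(3,4,5-trimethoxyphenyl)prop-2-en-1-yl]furan-2,4(3H,5H)-dione
Conditions: N,N'-bis[trans-2-(2-phenylpyrrol-1-yl)cyclohexyl]guanidinium tetrakis[3,5-bis(trifluoromethyl)phenyl]borate (20 mol %) of the handedness that delivers 8, toluene, 40 °C, several days
Reagents that add atoms: none
Why: In this hydrogen-bond-donor-catalysed enantioselective Claisen rearrangement of an O-allyl β-keto ester enol ether, the ring fixes the enol ether geometry (OMe cis to the allyloxy group) and the E-cinnamyl unit reacts through a chair that places aryl anti to the C4 carbonyl carbon, which sets the (3S,1'R) relative configuration of both new stereocentres, while the chiral guanidinium ion bound at the two vicinal ether oxygens selects the enantiotopic face.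

Step 6
Reactants: 8 (3S)-3-methoxy-3-[(1R)-1-(3,4,5-trimethoxyphenyl)prop-2-en-1-yl]furan-2,4(3H,5H)-dione; 9 (E)-but-2-enal (crotonaldehyde, 5 equiv)
Product: 10 (2E,4R)-4-[(3S)-3-methoxy-2,4-dioxooxolan-3-yl]-4-(3,4,5-trimethoxyphenyl)but-2-enal
Conditions: second-generation Hoveyda–Grubbs catalyst (5 mol %), CH2Cl2, 40 °C
Reagents that add atoms: none
Why: Cross metathesis of a hindered terminal alkene that does not homodimerise with an excess of an electron-poor partner should give the E-enal under neutral conditions that the base-sensitive dione tolerates, and the two stereocentres are not involved.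

Step 7
Reactants: 10 (2E,4R)-4-[(3S)-3-methoxy-2,4-dioxooxolan-3-yl]-4-(3,4,5-trimethoxyphenyl)but-2-enal
Product: 11 (3S)-3-methoxy-3-[(1R,2R)-2-methyl-1-(3,4,5-trimethoxyphenyl)-4-(trimethylsilyloxy)but-3-en-1-yl]furan-2,4(3H,5H)-dione (E/Z mixture at the enol ether)
Conditions: Me2CuLi (from MeLi and CuI, 1.5 equiv), Me3SiCl (3 equiv), THF, −78 °C; Et3N, cold aq. NaHCO3
Reagents that add atoms: lithium dimethylcuprate [Li+].C[Cu-]C; chlorotrimethylsilane C[Si](C)(C)Cl
Why: The Me3SiCl-accelerated Gilman conjugate addition is much faster than attack at the hindered ketone or the lactone, and in the A(1,3)-minimised conformer C4–H eclipses the alkene so the cuprate enters anti to the quaternary carbon, which gives the methyl/aryl syn centre with the enolate trapped at once as its silyl ether.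

Step 8
Reactants: 11 silyl enol ether (name as above); 12 allyl methyl carbonate
Product: 13 (3S,4R)-4-[(3S)-3-methoxy-2,4-dioxooxolan-3-yl]-3-methyl-2-(prop-2-en-1-yl)-4-(3,4,5-trimethoxyphenyl)butanal (both C2 epimers)
Conditions: Pd2(dba)3·CHCl3 (2.5 mol %), dppe (6 mol %), THF, rt → 40 °C
Reagents that add atoms: none
Why: In this Tsuji allylation of a silyl enol ether under neutral conditions, methoxide set free on ionisation of the carbonate removes silicon and the enolate is captured within the ion pair by the π-allylpalladium cation, and the new centre forms as a mixture, which is harmless because step 9 planarises it.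

Step 9
Reactants: 13 (3S,4R)-4-[(3S)-3-methoxy-2,4-dioxooxolan-3-yl]-3-methyl-2-(prop-2-en-1-yl)-4-(3,4,5-trimethoxyphenyl)butanal
Product: 16 (1S,5R,6R,7S)-3-hydroxy-5-methoxy-7-methyl-1-(prop-2-en-1-yl)-6-(3,4,5-trimethoxyphenyl)bicyclo[3.2.1]oct-2-ene-4,8-dione, via formyl cyclopentanone 14 (not isolated), via aldol adduct 15 (not isolated)
Conditions: KOt-Bu (2.2 equiv), THF–t-BuOH (5:1), 0.01 M, −20 °C → rt; 1 M HCl
Reagents that add atoms: none
Why: Proposed new method: KOt-Bu reversibly enolises the aldehyde, whose α-carbon (C1) attacks the doubly activated lactone carbonyl (C8) of the furan-2,4-dione in a Dieckmann-type transacylation that expels the C3–O alkoxide inside the molecule (14), and the hydroxyacetyl enediolate thus unmasked adds through C3 to the now non-enolisable formyl carbon C2 (15) and loses hydroxide by E1cB to give the delocalised diosphenolate of 16. The closest known reaction types are the Dieckmann and Lacey–Dieckmann condensations, the reversible Claisen formylation of ketones and the intramolecular aldol condensation of 1,5-dicarbonyl compounds; what is new is their coupling on an α-branched aldehyde enolate, so that a quaternary 2-formyl ketone is made and consumed in the same flask. The cyclopentanone (C1, C8, C5, C6, C7) closes 5-(enolexo)-exo-trig at the lactone carbonyl and the cyclohexenone (C1, C2, C3, C4, C5, C8) closes 6-(enolendo)-exo-trig at the formyl group. The only new stereocentre that survives, quaternary C1, is planar in the enolate (both epimers of 13 converge) and is dictated by C5, because only the isomer with formyl and hydroxyacetyl groups cis on the five-membered ring can bridge, while the trans isomer returns to the enolate by retro-Claisen attack of its own alkoxide. The step needs acylation at the lactone rather than aldol addition at the C4 ketone, and C- rather than O-acylation; both alternatives are reversible dead ends, whereas dehydration to the far better stabilised diosphenolate is the one irreversible exit. C5, C6 and C7 carry no acidic hydrogen and are not touched.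

Step 10
Reactants: 16 (1S,5R,6R,7S)-3-hydroxy-5-methoxy-7-methyl-1-(prop-2-en-1-yl)-6-(3,4,5-trimethoxyphenyl)bicyclo[3.2.1]oct-2-ene-4,8-dione
Product: 17 (1S,5R,6R,7S)-3,5-dimethoxy-7-methyl-1-(prop-2-en-1-yl)-6-(3,4,5-trimethoxyphenyl)bicyclo[3.2.1]oct-2-ene-4,8-dione
Conditions: Me2SO4 (1.5 equiv), K2CO3, acetone, rt
Reagents that add atoms: dimethyl sulfate COS(=O)(=O)OC
Why: A diosphenolate is O-alkylated by a hard methylating agent, C-methylation at C2 is blocked by the neighbouring quaternary bridgehead, and the enol can form only towards C2.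

Step 11
Reactants: 17 (1S,5R,6R,7S)-3,5-dimethoxy-7-methyl-1-(prop-2-en-1-yl)-6-(3,4,5-trimethoxyphenyl)bicyclo[3.2.1]oct-2-ene-4,8-dione
Product: 18 (1S,4R,5S,6R,7S)-4-hydroxy-3,5-dimethoxy-7-methyl-1-(prop-2-en-1-yl)-6-(3,4,5-trimethoxyphenyl)bicyclo[3.2.1]oct-2-en-8-one
Conditions: NaBH4 (1.0 equiv), CeCl3·7H2O (1.2 equiv), MeOH–CH2Cl2, −78 °C
Reagents that add atoms: none
Why: In this Luche 1,2-reduction the enone carbonyl C4 should react before the C8 ketone, which is shielded by two fully substituted bridgeheads, and hydride enters from the face syn to the C8 bridge because the endo aryl group on C6 covers the other face, which places the hydroxyl group endo (4R).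

Step 12
Reactants: 18 (1S,4R,5S,6R,7S)-4-hydroxy-3,5-dimethoxy-7-methyl-1-(prop-2-en-1-yl)-6-(3,4,5-trimethoxyphenyl)bicyclo[3.2.1]oct-2-en-8-one
Product: 19 (1S,4R,5S,6R,7S)-3,5-dimethoxy-7-methyl-8-oxo-1-(prop-2-en-1-yl)-6-(3,4,5-trimethoxyphenyl)bicyclo[3.2.1]oct-2-en-4-yl acetate (CNP0181407.1)
Conditions: Ac2O, pyridine, DMAP (cat.), CH2Cl2, rt
Reagents that add atoms: acetic anhydride CC(=O)OC(C)=O
Why: DMAP-catalysed acetylation of the hindered secondary alcohol affects no stereocentre.

**Compound list**
1 | methyl (E)-3-(3,4,5-trimethoxyphenyl)prop-2-enoate | COC(=O)/C=C/c1cc(OC)c(OC)c(OC)c1 | starting material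
2 | (E)-3-(3,4,5-trimethoxyphenyl)prop-2-en-1-ol | OC/C=C/c1cc(OC)c(OC)c(OC)c1 | intermediate
3 | methyl glycolate | COC(=O)CO | starting material
4 | methoxyacetyl chloride | COCC(=O)Cl | starting material
5 | methyl 2-[(2-methoxyacetyl)oxy]acetate | COCC(=O)OCC(=O)OC | intermediate
6 | 4-hydroxy-3-methoxyfuran-2(5H)-one | COC1=C(O)COC1=O | intermediate
7 | 3-methoxy-4-{[(E)-3-(3,4,5-trimethoxyphenyl)prop-2-en-1-yl]oxy}furan-2(5H)-one | COC1=C(OC/C=C/c2cc(OC)c(OC)c(OC)c2)COC1=O | intermediate
8 | (3S)-3-methoxy-3-[(1R)-1-(3,4,5-trimethoxyphenyl)prop-2-en-1-yl]furan-2,4(3H,5H)-dione | C=C[C@H](c1cc(OC)c(OC)c(OC)c1)[C@]2(OC)C(=O)COC2=O | intermediate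
9 | (E)-but-2-enal | C/C=C/C=O | starting material
10 | (2E,4R)-4-[(3S)-3-methoxy-2,4-dioxooxolan-3-yl]-4-(3,4,5-trimethoxyphenyl)but-2-enal | O=C/C=C/[C@H](c1cc(OC)c(OC)c(OC)c1)[C@]2(OC)C(=O)COC2=O | intermediate
11 | (3S)-3-methoxy-3-[(1R,2R)-2-methyl-1-(3,4,5-trimethoxyphenyl)-4-(trimethylsilyloxy)but-3-en-1-yl]furan-2,4(3H,5H)-dione (E/Z mixture) | C[C@H](C=CO[Si](C)(C)C)[C@H](c1cc(OC)c(OC)c(OC)c1)[C@]2(OC)C(=O)COC2=O | intermediate
12 | allyl methyl carbonate | C=CCOC(=O)OC | starting material
13 | (3S,4R)-4-[(3S)-3-methoxy-2,4-dioxooxolan-3-yl]-3-methyl-2-(prop-2-en-1-yl)-4-(3,4,5-trimethoxyphenyl)butanal (C2 epimers) | O=CC(CC=C)[C@@H](C)[C@H](c1cc(OC)c(OC)c(OC)c1)[C@]2(OC)C(=O)COC2=O | intermediate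
14 | (1S,2S,3R,4R)-4-(2-hydroxyacetyl)-4-methoxy-2-methyl-5-oxo-1-(prop-2-en-1-yl)-3-(3,4,5-trimethoxyphenyl)cyclopentane-1-carbaldehyde | C=CC[C@]1(C=O)C(=O)[C@@](OC)(C(=O)CO)[C@@H](c2cc(OC)c(OC)c(OC)c2)[C@@H]1C | intermediate
15 | (1S,5R,6R,7S)-2,3-dihydroxy-5-methoxy-7-methyl-1-(prop-2-en-1-yl)-6-(3,4,5-trimethoxyphenyl)bicyclo[3.2.1]octane-4,8-dione (C2 and C3 undefined) | C=CC[C@]12C(O)C(O)C(=O)[C@](OC)(C1=O)[C@@H](c3cc(OC)c(OC)c(OC)c3)[C@@H]2C | intermediate
16 | (1S,5R,6R,7S)-3-hydroxy-5-methoxy-7-methyl-1-(prop-2-en-1-yl)-6-(3,4,5-trimethoxyphenyl)bicyclo[3.2.1]oct-2-ene-4,8-dione | C=CC[C@]12C=C(O)C(=O)[C@](OC)(C1=O)[C@@H](c3cc(OC)c(OC)c(OC)c3)[C@@H]2C | intermediate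
17 | (1S,5R,6R,7S)-3,5-dimethoxy-7-methyl-1-(prop-2-en-1-yl)-6-(3,4,5-trimethoxyphenyl)bicyclo[3.2.1]oct-2-ene-4,8-dione | C=CC[C@]12C=C(OC)C(=O)[C@](OC)(C1=O)[C@@H](c3cc(OC)c(OC)c(OC)c3)[C@@H]2C | intermediate
18 | (1S,4R,5S,6R,7S)-4-hydroxy-3,5-dimethoxy-7-methyl-1-(prop-2-en-1-yl)-6-(3,4,5-trimethoxyphenyl)bicyclo[3.2.1]oct-2-en-8-one | C=CC[C@]12C=C(OC)[C@@H](O)[C@](OC)(C1=O)[C@@H](c3cc(OC)c(OC)c(OC)c3)[C@@H]2C | intermediate
19 | (1S,4R,5S,6R,7S)-3,5-dimethoxy-7-methyl-8-oxo-1-(prop-2-en-1-yl)-6-(3,4,5-trimethoxyphenyl)bicyclo[3.2.1]oct-2-en-4-yl acetate | C=CC[C@]12C=C(OC)[C@@H](OC(C)=O)[C@](OC)(C1=O)[C@@H](c1cc(OC)c(OC)c(OC)c1)[C@@H]2C | target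

Total step count: 12. Longest linear sequence: 11 steps (steps 2–12, from 3 and 4).

**Steps most likely to fail**

Step 9. Formyl transfer may outrun the bridging aldol closure. This would be retro-Claisen cleavage of the non-enolisable β-keto aldehyde by its own alkoxide or by tert-butoxide. Alternatively, the material may be parked in reversible aldol adducts at the C4 ketone.

Step 5. The push–pull enol ether may rearrange too slowly under hydrogen-bond catalysis, because the ring lactone carbonyl cannot take part in two-point binding. A racemic thermal background, an unfavourable equilibrium (loss of styrene conjugation) or weak face selection could then dominate. The fallback replaces the sigmatropic step by metal-catalysed allylation. It sets out from 2 and 6 and comes back at 8.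
- ClCO2Me and pyridine convert 2 into (E)-3-(3,4,5-trimethoxyphenyl)prop-2-en-1-yl methyl carbonate F1.
- F1 alkylates 6 at C3 in a branched-selective asymmetric allylic alkylation. Conditions: [Ir(cod)Cl]2, binaphthol-derived phosphoramidite bearing a bis(1-phenylethyl)amine unit, 1,5,7-triazabicyclo[4.4.0]dec-5-ene, THF.
- The ligand sets the benzylic centre. The diastereomers at the quaternary carbon are separated if needed.

Step 8. The transient, not yet allylated aldehyde enolate may attack the lactone before it meets the π-allylpalladium cation (premature ring closure), or a second allylation may occur. The fallback avoids any enolate. It sets out from 11 and comes back at 13.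
- N-Bromosuccinimide (THF, −78 °C) gives (3S,4R)-2-bromo-4-[(3S)-3-methoxy-2,4-dioxooxolan-3-yl]-3-methyl-4-(3,4,5-trimethoxyphenyl)butanal F2.
- Keck radical allylation (allyltributylstannane, AIBN, benzene, 80 °C) replaces bromine by allyl under neutral conditions.

**Further compounds**
F1 | step 5 | (E)-3-(3,4,5-trimethoxyphenyl)prop-2-en-1-yl methyl carbonate | COC(=O)OC/C=C/c1cc(OC)c(OC)c(OC)c1
F2 | step 8 | (3S,4R)-2-bromo-4-[(3S)-3-methoxy-2,4-dioxooxolan-3-yl]-3-methyl-4-(3,4,5-trimethoxyphenyl)butanal | O=CC(Br)[C@@H](C)[C@H](c1cc(OC)c(OC)c(OC)c1)[C@]2(OC)C(=O)COC2=O
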